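The route rests on disconnecting the C2–C3 bond of the 2,3-dihydro-1,4-benzodioxine ring, between the carbon carrying CH2OH and the benzylic carbon carrying the syringyl ring. The key step exploits two features: both carbons hang from the catechol oxygens O1 and O4, a built-in two-atom tether, and C3 is benzylic to an electron-rich 4-oxygenated arene. The precursor is an open catechol diether with an aryloxyacetaldehyde arm on O1 and a 4-silyloxy-3,5-dimethoxybenzyl ether on O4. In one operation DDQ converts the benzylic CH2 into an oxocarbenium ion and a chiral enamine of the aldehyde closes the dioxane ring, setting both stereocentres. Olefination and desilylation complete the stilbene.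

Key step: step 6

Remark: ring atoms are numbered as in 2,3-dihydro-1,4-benzodioxine (O1, C2 carrying the one-carbon arm, C3 carrying the aryl group, O4), and the (E)-anti enamine is assumed to be the reacting enamine geometry in step 6.

Step 1
Reactants: 1 3,4-dihydroxybenzaldehyde; 2 allyl bromide
Product: 3 3-hydroxy-4-(prop-2-en-1-yloxy)benzaldehyde
Conditions: NaHCO3, NaI (cat.), DMF, 40 °C
Reagents that add atoms: none
Why: Williamson etherification that should be selective for the 4-OH, because the phenol para to the formyl group is the more acidic one and the only one ionised by hydrogen carbonate.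

Step 2
Reactants: 4 syringaldehyde (4-hydroxy-3,5-dimethoxybenzaldehyde)
Product: 5 4-[(tert-butyldimethylsilyl)oxy]-3,5-dimethoxybenzaldehyde
Conditions: TBSCl, imidazole, DMF, rt
Reagents that add atoms: tert-butyldimethylsilyl chloride (TBSCl), CC(C)(C)[Si](C)(C)Cl
Why: imidazole-promoted O-silylation of the phenol, which masks the future free 4-OH so that the benzylic position cannot ionise to a quinone methide in the following steps.

Step 3
Reactants: 5 4-[(tert-butyldimethylsilyl)oxy]-3,5-dimethoxybenzaldehyde
Product: 6 {4-[(tert-butyldimethylsilyl)oxy]-3,5-dimethoxyphenyl}methanol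
Conditions: NaBH4, MeOH/THF, 0 °C
Reagents that add atoms: none
Why: borohydride reduction of the aryl aldehyde to the benzylic alcohol, short and cold enough for the hindered aryl silyl ether to survive.

Step 4
Reactants: 3 3-hydroxy-4-(prop-2-en-1-yloxy)benzaldehyde; 6 {4-[(tert-butyldimethylsilyl)oxy]-3,5-dimethoxyphenyl}methanol
Product: 7 3-({4-[(tert-butyldimethylsilyl)oxy]-3,5-dimethoxybenzyl}oxy)-4-(prop-2-en-1-yloxy)benzaldehyde
Conditions: PPh3, DIAD, THF, 0 °C to rt
Reagents that add atoms: none
Why: Mitsunobu etherification of the remaining phenol with the primary benzylic alcohol under neutral conditions, which should spare the base-labile aryl silyl ether, the aldehyde and the allyl ether.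

Step 5
Reactants: 7 3-({4-[(tert-butyldimethylsilyl)oxy]-3,5-dimethoxybenzyl}oxy)-4-(prop-2-en-1-yloxy)benzaldehyde
Product: 9 2-[2-({4-[(tert-butyldimethylsilyl)oxy]-3,5-dimethoxybenzyl}oxy)-4-formylphenoxy]acetaldehyde, via vicinal diol 8 (not isolated)
Conditions: OsO4 (2 mol %), NaIO4, 2,6-lutidine, dioxane/H2O, rt
Reagents that add atoms: NaIO4 (sodium metaperiodate), [Na+].[O-]I(=O)(=O)=O, the terminal oxidant whose oxygen reaches the substrate through catalytic OsO4, O=[Os](=O)(=O)=O
Why: Lemieux–Johnson oxidative cleavage, in which the only alkene is dihydroxylated and the diol is cleaved by periodate, with 2,6-lutidine suppressing over-oxidation.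

Step 6
Reactants: 9 2-[2-({4-[(tert-butyldimethylsilyl)oxy]-3,5-dimethoxybenzyl}oxy)-4-formylphenoxy]acetaldehyde
Product: 12 (2R,3R)-3-{4-[(tert-butyldimethylsilyl)oxy]-3,5-dimethoxyphenyl}-2-(hydroxymethyl)-2,3-dihydro-1,4-benzodioxine-6-carbaldehyde, via oxocarbenium ion pair 10 (not isolated), via bicyclic dialdehyde 11 (not isolated)
Conditions: DDQ (2,3-dichloro-5,6-dicyano-1,4-benzoquinone), CH2Cl2, 0 °C; then (R)-2-[diphenyl(trimethylsilyloxy)methyl]pyrrolidine (20 mol %), −20 °C; then filtration, NaBH4, EtOH/CH2Cl2, −78 °C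
Reagents that add atoms: none
Why: Proposed new method: DDQ should abstract hydride from the OCH2Ar group of 9 (the only benzylic C–H, activated by the ether oxygen and the 4-silyloxy-3,5-dimethoxyphenyl ring, while the formyl group deactivates the catechol ring) to give oxocarbenium ion pair 10; once the oxidant is spent, the amine condenses with the only enolisable carbonyl group and the enamine carbon attacks the oxocarbenium carbon, forming the C2–C3 bond and, after hydrolysis of the iminium ion, dialdehyde 11. The closest known reaction type is the amine-catalysed enantioselective oxidative coupling of benzylic ethers with aldehydes through DDQ-generated oxocarbenium ions, which is intermolecular and has not been used with aryl benzyl ethers or to close a ring. The 1,4-dioxane ring closes in a 6-(enolexo)-endo-trig mode, with the two catechol oxygens as a rigid tether that places the nucleophilic and the electrophilic carbon in a 1,6-relationship. C2 is set by the catalyst: the CPh2(OSiMe3) group of the (R)-pyrrolidine shields one face of the (E)-anti enamine, so the cation should add to the open face and give 2S in 11 (2R after reduction, by a change of priorities only). C3 is set relative to C2 by a half-chair transition state in which the aryl group of the (E)-oxocarbenium ion and the enamine arm are both pseudo-equatorial, which should give the trans ring (3R). The step also needs the α-aryloxy aliphatic aldehyde to be reduced ahead of the aromatic one, which the higher electrophilicity of the former and the deactivation of the 3,4-dialkoxybenzaldehyde should secure at −78 °C, and this prompt reduction freezes the epimerisable C2 centre.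

Step 7
Reactants: 13 3,5-dihydroxybenzaldehyde
Product: 14 3,5-bis[(tert-butyldimethylsilyl)oxy]benzaldehyde
Conditions: TBSCl, imidazole, DMF, rt
Reagents that add atoms: tert-butyldimethylsilyl chloride (TBSCl), CC(C)(C)[Si](C)(C)Cl
Why: imidazole-promoted O-silylation of both phenols, chosen so that all phenol protecting groups of the route fall in one final operation.

Step 8
Reactants: 14 3,5-bis[(tert-butyldimethylsilyl)oxy]benzaldehyde
Product: 15 {3,5-bis[(tert-butyldimethylsilyl)oxy]phenyl}methanol
Conditions: NaBH4, MeOH/THF, 0 °C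
Reagents that add atoms: none
Why: borohydride reduction of the aryl aldehyde to the benzylic alcohol.

Step 9
Reactants: 15 {3,5-bis[(tert-butyldimethylsilyl)oxy]phenyl}methanol
Product: 16 diethyl {3,5-bis[(tert-butyldimethylsilyl)oxy]benzyl}phosphonate
Conditions: ZnI2, P(OEt)3, toluene, reflux
Reagents that add atoms: triethyl phosphite, CCOP(OCC)OCC
Why: one-flask phosphonylation of a benzylic alcohol, in which ZnI2 activates the C–O bond, the phosphite attacks the benzylic carbon and the phosphonium ion is dealkylated by iodide as in the Michaelis–Arbuzov reaction.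

Step 10
Reactants: 12 (2R,3R)-3-{4-[(tert-butyldimethylsilyl)oxy]-3,5-dimethoxyphenyl}-2-(hydroxymethyl)-2,3-dihydro-1,4-benzodioxine-6-carbaldehyde; 16 diethyl {3,5-bis[(tert-butyldimethylsilyl)oxy]benzyl}phosphonate
Product: 17 [(2R,3R)-6-[(E)-2-{3,5-bis[(tert-butyldimethylsilyl)oxy]phenyl}ethenyl]-3-{4-[(tert-butyldimethylsilyl)oxy]-3,5-dimethoxyphenyl}-2,3-dihydro-1,4-benzodioxin-2-yl]methanol
Conditions: NaH, 15-crown-5 (cat.), THF, 0 °C to rt
Reagents that add atoms: none
Why: Horner–Wadsworth–Emmons olefination in which the aryl-stabilised phosphonate anion adds reversibly and the anti adduct eliminates, which should give the (E)-stilbene, while an extra equivalent of base covers the free alcohol and neither C2–H nor C3–H is acidic enough to epimerise.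

Step 11
Reactants: 17 [(2R,3R)-6-[(E)-2-{3,5-bis[(tert-butyldimethylsilyl)oxy]phenyl}ethenyl]-3-{4-[(tert-butyldimethylsilyl)oxy]-3,5-dimethoxyphenyl}-2,3-dihydro-1,4-benzodioxin-2-yl]methanol
Product: 18 target
Conditions: TBAF, AcOH, THF, 0 °C
Reagents that add atoms: none
Why: fluoride-driven cleavage of the three aryl silyl ethers, buffered with acetic acid so that the freed syringyl phenoxide does not expel the benzylic aryloxide through a quinone methide and the trans ring should be preserved.

Compound list
1 | 3,4-dihydroxybenzaldehyde | O=Cc1ccc(O)c(O)c1 | starting material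
2 | allyl bromide (3-bromoprop-1-ene) | C=CCBr | starting material
3 | 3-hydroxy-4-(prop-2-en-1-yloxy)benzaldehyde | O=Cc1ccc(OCC=C)c(O)c1 | intermediate
4 | syringaldehyde (4-hydroxy-3,5-dimethoxybenzaldehyde) | COc1cc(C=O)cc(OC)c1O | starting material
5 | 4-[(tert-butyldimethylsilyl)oxy]-3,5-dimethoxybenzaldehyde | COc1cc(C=O)cc(OC)c1O[Si](C)(C)C(C)(C)C | intermediate
6 | {4-[(tert-butyldimethylsilyl)oxy]-3,5-dimethoxyphenyl}methanol | COc1cc(CO)cc(OC)c1O[Si](C)(C)C(C)(C)C | intermediate
7 | 3-({4-[(tert-butyldimethylsilyl)oxy]-3,5-dimethoxybenzyl}oxy)-4-(prop-2-en-1-yloxy)benzaldehyde | O=Cc1ccc(OCC=C)c(OCc2cc(OC)c(O[Si](C)(C)C(C)(C)C)c(OC)c2)c1 | intermediate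
8 | 3-({4-[(tert-butyldimethylsilyl)oxy]-3,5-dimethoxybenzyl}oxy)-4-(2,3-dihydroxypropoxy)benzaldehyde, racemic at the carbinol carbon, formed and consumed in the flask | O=Cc1ccc(OCC(O)CO)c(OCc2cc(OC)c(O[Si](C)(C)C(C)(C)C)c(OC)c2)c1 | intermediate
9 | 2-[2-({4-[(tert-butyldimethylsilyl)oxy]-3,5-dimethoxybenzyl}oxy)-4-formylphenoxy]acetaldehyde | O=CCOc1ccc(C=O)cc1OCc1cc(OC)c(O[Si](C)(C)C(C)(C)C)c(OC)c1 | intermediate
10 | O-aryl oxocarbenium ion of 9 as its ion pair with 2,3-dichloro-5,6-dicyano-4-hydroxyphenolate, formed and consumed in the flask | O=CCOc1ccc(C=O)cc1[O+]=Cc1cc(OC)c(O[Si](C)(C)C(C)(C)C)c(OC)c1.[O-]c1c(Cl)c(Cl)c(O)c(C#N)c1C#N | intermediate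
11 | (2S,3R)-3-{4-[(tert-butyldimethylsilyl)oxy]-3,5-dimethoxyphenyl}-2,3-dihydro-1,4-benzodioxine-2,6-dicarbaldehyde, trans, formed and consumed in the flask | COc1cc([C@H]2Oc3cc(C=O)ccc3O[C@@H]2C=O)cc(OC)c1O[Si](C)(C)C(C)(C)C | intermediate
12 | (2R,3R)-3-{4-[(tert-butyldimethylsilyl)oxy]-3,5-dimethoxyphenyl}-2-(hydroxymethyl)-2,3-dihydro-1,4-benzodioxine-6-carbaldehyde | COc1cc([C@H]2Oc3cc(C=O)ccc3O[C@@H]2CO)cc(OC)c1O[Si](C)(C)C(C)(C)C | intermediate
13 | 3,5-dihydroxybenzaldehyde | O=Cc1cc(O)cc(O)c1 | starting material
14 | 3,5-bis[(tert-butyldimethylsilyl)oxy]benzaldehyde | O=Cc1cc(O[Si](C)(C)C(C)(C)C)cc(O[Si](C)(C)C(C)(C)C)c1 | intermediate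
15 | {3,5-bis[(tert-butyldimethylsilyl)oxy]phenyl}methanol | OCc1cc(O[Si](C)(C)C(C)(C)C)cc(O[Si](C)(C)C(C)(C)C)c1 | intermediate
16 | diethyl {3,5-bis[(tert-butyldimethylsilyl)oxy]benzyl}phosphonate | CCOP(=O)(Cc1cc(O[Si](C)(C)C(C)(C)C)cc(O[Si](C)(C)C(C)(C)C)c1)OCC | intermediate
17 | [(2R,3R)-6-[(E)-2-{3,5-bis[(tert-butyldimethylsilyl)oxy]phenyl}ethenyl]-3-{4-[(tert-butyldimethylsilyl)oxy]-3,5-dimethoxyphenyl}-2,3-dihydro-1,4-benzodioxin-2-yl]methanol | COc1cc([C@H]2Oc3cc(/C=C/c4cc(O[Si](C)(C)C(C)(C)C)cc(O[Si](C)(C)C(C)(C)C)c4)ccc3O[C@@H]2CO)cc(OC)c1O[Si](C)(C)C(C)(C)C | intermediate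
18 | 5-[(E)-2-[(2R,3R)-3-(4-hydroxy-3,5-dimethoxyphenyl)-2-(hydroxymethyl)-2,3-dihydro-1,4-benzodioxin-6-yl]ethenyl]benzene-1,3-diol | COc1cc([C@H]2Oc3cc(/C=C/c4cc(O)cc(O)c4)ccc3O[C@@H]2CO)cc(OC)c1O | target

Total step count: 11.
Longest linear sequence: 7 steps (steps 2, 3, 4, 5, 6, 10 and 11, from syringaldehyde 4 to the target 18).

Steps most likely to fail

Step 6 (proposed new method). The oxocarbenium ion pair may be consumed by the amine (aminal formation, or oxidation of the enamine by residual oxidant) or by adventitious water (oxidative debenzylation) faster than the enamine closes the ring. The closure may also proceed with poor facial control. The fallback keeps the same ring-closing C2–C3 bond but delivers the electrophile as a neutral para-quinone methide, made in a separate operation with an oxidant that is filtered off. It relies on known chemistry: the Ag2O oxidation of 4-alkyl-2,6-dimethoxyphenols to para-quinone methides and the amine-catalysed enantioselective 1,6-addition of aldehyde-derived enamines to para-quinone methides. It sets out from 9, whose aryl silyl ether is cleaved (TBAF, AcOH, THF, 0 °C) to 2-{4-formyl-2-[(4-hydroxy-3,5-dimethoxybenzyl)oxy]phenoxy}acetaldehyde F1. Oxidation with Ag2O (CH2Cl2, rt, then filtration) should give the aryloxy-substituted quinone methide F2, which is not isolated. The same (R)-pyrrolidine catalyst should close F2 to the phenolic bicyclic dialdehyde F3, also not isolated, which is reduced as in step 6 to the phenolic hydroxymethyl aldehyde F4. Olefination of F4 with 16 under the conditions of step 10, with one more equivalent of NaH, should give the resorcinol bis-silyl ether of the target, F5. The conditions of step 11 then bring the sequence back to the route at 18.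

Step 5. The aryloxyacetaldehyde may be lost as its hydrate or as oligomers during the aqueous periodate cleavage, and the electron-rich benzyl ether may be over-oxidised. The fallback brings in the two-carbon arm at the alcohol oxidation level and oxidises it without water. It sets out from 1, which is alkylated selectively at the 4-OH with commercial (2-bromoethoxy)(tert-butyl)dimethylsilane (NaHCO3, NaI, DMF, 60 °C) to 4-{2-[(tert-butyldimethylsilyl)oxy]ethoxy}-3-hydroxybenzaldehyde F6. Mitsunobu coupling with 6 as in step 4 should give the bis-silyl diether aldehyde F7. AcOH/THF/H2O at rt should cleave only the alkyl silyl ether, giving the primary alcohol F8. Dess–Martin oxidation (NaHCO3, CH2Cl2, rt) then returns to the route at 9.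

Step 9. The Lewis acid and iodide at reflux may strip the aryl silyl ethers, or the meta-dioxygenated benzylic alcohol may ionise too slowly for phosphonylation. The fallback is the classical two-stage sequence. It sets out from 15, which the Appel reaction (CBr4, PPh3, CH2Cl2, 0 °C) should convert into 3,5-bis[(tert-butyldimethylsilyl)oxy]benzyl bromide F9. Heating F9 in neat P(OEt)3 (Michaelis–Arbuzov reaction, 130 °C) returns to the route at 16.

Further compounds
F1 | step 6 | 2-{4-formyl-2-[(4-hydroxy-3,5-dimethoxybenzyl)oxy]phenoxy}acetaldehyde | O=CCOc1ccc(C=O)cc1OCc1cc(OC)c(O)c(OC)c1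
F2 | step 6 | 2-(2-{[(3,5-dimethoxy-4-oxocyclohexa-2,5-dien-1-ylidene)methyl]oxy}-4-formylphenoxy)acetaldehyde (aryloxy-substituted para-quinone methide, not isolated) | O=CCOc1ccc(C=O)cc1OC=C1C=C(OC)C(=O)C(OC)=C1
F3 | step 6 | (2S,3R)-3-(4-hydroxy-3,5-dimethoxyphenyl)-2,3-dihydro-1,4-benzodioxine-2,6-dicarbaldehyde (not isolated) | COc1cc([C@H]2Oc3cc(C=O)ccc3O[C@@H]2C=O)cc(OC)c1O
F4 | step 6 | (2R,3R)-3-(4-hydroxy-3,5-dimethoxyphenyl)-2-(hydroxymethyl)-2,3-dihydro-1,4-benzodioxine-6-carbaldehyde | COc1cc([C@H]2Oc3cc(C=O)ccc3O[C@@H]2CO)cc(OC)c1O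
F5 | step 6 | the target with both resorcinol oxygens as tert-butyldimethylsilyl ethers, (2R,3R), (E) | COc1cc([C@H]2Oc3cc(/C=C/c4cc(O[Si](C)(C)C(C)(C)C)cc(O[Si](C)(C)C(C)(C)C)c4)ccc3O[C@@H]2CO)cc(OC)c1O
F6 | step 5 | 4-{2-[(tert-butyldimethylsilyl)oxy]ethoxy}-3-hydroxybenzaldehyde | O=Cc1ccc(OCCO[Si](C)(C)C(C)(C)C)c(O)c1
F7 | step 5 | 3-({4-[(tert-butyldimethylsilyl)oxy]-3,5-dimethoxybenzyl}oxy)-4-{2-[(tert-butyldimethylsilyl)oxy]ethoxy}benzaldehyde | O=Cc1ccc(OCCO[Si](C)(C)C(C)(C)C)c(OCc2cc(OC)c(O[Si](C)(C)C(C)(C)C)c(OC)c2)c1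
F8 | step 5 | 3-({4-[(tert-butyldimethylsilyl)oxy]-3,5-dimethoxybenzyl}oxy)-4-(2-hydroxyethoxy)benzaldehyde | O=Cc1ccc(OCCO)c(OCc2cc(OC)c(O[Si](C)(C)C(C)(C)C)c(OC)c2)c1
F9 | step 9 | 3,5-bis[(tert-butyldimethylsilyl)oxy]benzyl bromide | BrCc1cc(O[Si](C)(C)C(C)(C)C)cc(O[Si](C)(C)C(C)(C)C)c1
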